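## The problem

Target 28 is an unbranched C20 chain ending in a 5,6-dihydro-2H-pyran-2-one. With the lactone carbonyl as C1, the ring oxygen sits on C5, free hydroxyls sit on C7, C9 and C11, and C12–C20 is a plain nonyl tail. There is only one ring, so the task is chain construction with four carbinol centres (5S, 7S, 9R, 11R), each one methylene apart, related 5,7-anti, 7,9-anti and 9,11-syn. Acyclic induction across a methylene is weak in additions to β-oxygenated aldehydes, so C5, C7 and C9 are best set by reagent control. A 1,3-relationship can, however, be relayed reliably through a six-membered cyclic template, and that is the opening for C11. The unsaturated lactone is the fragile part: base invites oxa-Michael addition of the C7 hydroxyl to C3, ring opening or β-elimination, and hydrogenation would saturate C2=C3, so it has to be made late and unveiled under acid. The β-oxygenated aldehydes met on the way eliminate easily and must be made and used without base. The enabling feature is that C11 is syn to C9 and borders an unfunctionalised tail. Its oxygen can be placed on C13 of an (E)-C11=C12 allylic alcohol of either configuration, moved to C11 by a reversible 1,3-shift, and fixed there as the all-equatorial 2-phenyl-1,3-dioxane O9–C9–C10–C11–O11. Hydrogenation of the leftover C12=C13 alkene then gives the nonyl chain.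

## Retrosynthesis

**28 to 27.** The last operation removes two acid-labile groups, the O9/O11 benzylidene acetal and the C7 silyl ether. The acetal is the one created by the key step, so no protecting-group exchange is needed, and acid is chosen because the enoate does not tolerate base.

**27 to 22.** The lactone is opened at C2=C3 (ring-closing metathesis of acrylate 26), then at the O5–C1 acyl bond (alcohol 24 plus acryloyl chloride 25), then at C4–C5 (aldehyde 22 plus allylborane 4). A Z-selective olefination followed by lactonisation would need C5–OH protection and an ozonolysis, one step more, and would leave alkene geometry as a selectivity issue; in the metathesis the ring enforces it. Aldehyde 22 is simpler by a ring, a stereocentre and five carbons. The forward allyl transfer must set C5 (S), anti to C7, by reagent control.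

**22 to 20.** Aldehyde 22 comes from alcohol 21 and this from pivalate 20. The pivalate is kept as the C5 mask because it survives ozone, metathesis, the acidic rhenium step and hydrogenation, and leaves with hydride without touching acetal or silyl ether.

**20 to 19.** The nonyl tail is traced back to the (E)-C12=C13 alkene of 19, the trace left by the transposition. The forward step must saturate the alkene without hydrogenolysing the benzylic acetal.

**19 to 16 plus 17 (key disconnection).** Three C–O bonds are cut: C11–O and the two acetal bonds at the benzylic carbon. This leads to allylic alcohol 16, which has no C11 stereocentre and no defined configuration at C13, and to benzaldehyde dimethyl acetal 17. The neighbouring options are a third allylation cycle (protection, ozonolysis, chiral reagent, then separate acetalisation) or addition of a nonyl nucleophile to a C11 aldehyde with poor 1,3-control. The transposition instead uses stereorandom material and lets the cis-dioxane decide C11 while installing the diol protection. The forward reaction must deliver oxygen to C11 and not C13, syn to C9, and leave an E alkene.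

**16 to 12 plus 15.** The C11=C12 bond is cut by cross-metathesis into homoallylic alcohol 12 and racemic dec-1-en-3-ol 15. Alcohol 15 comes from octanal 13 and vinylmagnesium bromide 14 through the C12–C13 bond. The partner needs no stereocontrol, which is what makes this cut cheap.

**12 to 1.** Alcohol 12 is cut at C9–C10 into aldehyde 9 and allylborane 10. Aldehyde 9 comes by ozonolysis from silyl ether 7 of homoallylic alcohol 6, which is cut at C7–C8 into aldehyde 3 and allylborane 4. Aldehyde 3 comes from monopivalate 2 of propane-1,3-diol 1. Using the two enantiomeric boranes in turn gives the 7,9-anti pair, and carrying one alkene at a time keeps the two chain ends distinct.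

## Roads not taken

**Alternative 1:** The chain is cut at C6–C7 and C9–C10 at once. Propane-1,3-diol (1) would be allylated at both carbinol carbons in one transfer-hydrogenative operation with [Ir(cod)Cl]2 and a Cl,MeO-BIPHEP ligand to give (4R,6R)-nona-1,8-diene-4,6-diol A1, which holds C7 and C9 in the anti relationship.
- Merits: one catalytic step replaces steps 1–6 of the present route for these two centres, no stoichiometric chiral reagent is needed, and the enantiopurity of a C2-symmetric product is statistically upgraded.
- Weak points: A1 ends in two equivalent allyl groups. Monosilylation breaks the symmetry, but the two remaining monosubstituted alkenes look alike to a metathesis catalyst, so the C11=C12 cross-metathesis would need one of them masked first. A1 also leaves C11 and C5 open.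
- Comparison: for C7/C9 this road is clearly shorter. The chosen plan pays four to five extra steps for an unambiguous distinction of the chain ends (C5 as a pivalate, one alkene present at a time). The two are compatible: A1 could feed the same rhenium step once the alkenes are told apart.

**Alternative 2:** The ring is cut at C5–O. A 2-substituted cyclopentanone A2, epimeric at the future C5, would be oxidised by a Baeyer–Villiger monooxygenase while its epimers interconvert by enolisation, giving saturated lactone A3.
- Merits: C5 and the ring oxygen are set in one biocatalytic step from stereorandom ketone, with no chiral reagent and little waste; in that respect it is better than three stoichiometric operations.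
- Weak points: acceptance of a lipophilic C20 substrate carrying a silyl ether and an acetonide is uncertain. Enolisation of an α-alkyl cyclopentanone at enzyme-compatible pH may be slower than oxidation, which would erode the dynamic resolution. A3 lacks C2=C3, so α-functionalisation and oxidative elimination (two steps through an enolate next to β-oxygen) must follow. A2 already needs the C9/C11 syn diol in place, so this road does not touch the problem the key step solves.
- Comparison: counting ketone alkylation, oxidation and desaturation, the ring costs as many steps as allylation, acryloylation and metathesis. The chosen plan offers predictable facial control and no enzyme screening.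

**Alternative 3:** The ring is cut at C4–C5 and O–C1. Aldehyde A4 and (E)-1-methoxybuta-1,3-diene A5 would combine in a chiral-Lewis-acid-catalysed [4+2] cycloaddition to give the cis-2-methoxy-5,6-dihydro-2H-pyran A6, which is then oxidised at the acetal carbon to the lactone.
- Merits: two bonds, the ring and C5 are made in one catalytic step, and the protected lactone is two steps from the aldehyde instead of three. In step economy for the ring this road is better.
- Weak points: A5 is a weakly activated diene and needs a strong Lewis acid, high concentration and excess diene. The aliphatic β-silyloxy aldehyde A4 is precious at that stage, and its C7 centre may be matched or mismatched with the catalyst. The Lewis acid and the later acetal oxidation must spare the diol acetal.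
- Comparison: the chosen plan is one step longer here. It offers an allyl transfer whose face is set by the reagent alone and a ring closure that cannot give the wrong alkene geometry. A4 is the acetonide analogue of 22, so this endgame could be grafted on later.

Key step: step 9

Remark on the chemistry: atoms are numbered as in the target (C1 lactone carbonyl to C20 methyl) throughout. Re and Si refer to the aldehyde carbon with priorities O > chain > H. The C13 carbinol of 15 and 16 is deliberately a mixture of both configurations. Boranes 4 and 10 are taken as the commercial salt-free pentane solutions, and they are defined by their pinene origin and SMILES should the sign convention differ. TBS = tert-butyldimethylsilyl.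

## Route

Step 1
Reactants: 1 propane-1,3-diol
Product: 2 3-hydroxypropyl 2,2-dimethylpropanoate
Conditions: PivCl (0.35 equiv), pyridine, CH2Cl2, 0 °C → rt
Reagents that add atoms: pivaloyl chloride, CC(C)(C)C(=O)Cl
Why: Statistical mono-acylation of a symmetrical diol; the threefold excess of 1 should keep the bis-ester low, and surplus diol is removed by aqueous washing.

Step 2
Reactants: 2 3-hydroxypropyl 2,2-dimethylpropanoate
Product: 3 3-oxopropyl 2,2-dimethylpropanoate
Conditions: TEMPO (10 mol %), PhI(OAc)2 (1.1 equiv), CH2Cl2, rt
Reagents that add atoms: none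
Why: Oxoammonium-mediated alcohol oxidation stops at the aldehyde and is non-basic, which should avoid β-elimination of pivalate from this 3-acyloxy aldehyde; 3 is used without chromatography.

Step 3
Reactants: 3 3-oxopropyl 2,2-dimethylpropanoate; 4 (−)-B-allyldiisopinocampheylborane (from (+)-α-pinene)
Product: 6 (3S)-3-hydroxyhex-5-en-1-yl 2,2-dimethylpropanoate, via borinate ester 5 (not isolated)
Conditions: 4 (1.2 equiv), Et2O, −78 °C; then 3 M NaOH, 30% H2O2, 0 °C → rt
Reagents that add atoms: none
Why: Brown allylboration through a closed chair transition state; the (+)-α-pinene-derived borane delivers allyl to the Si face of 3, which should set C7 as (S) under reagent control, and the oxidative work-up releases the alcohol from borinate 5.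

Step 4
Reactants: 6 (3S)-3-hydroxyhex-5-en-1-yl 2,2-dimethylpropanoate
Product: 7 (3S)-3-[(tert-butyldimethylsilyl)oxy]hex-5-en-1-yl 2,2-dimethylpropanoate
Conditions: TBSCl, imidazole, DMF, rt
Reagents that add atoms: tert-butyldimethylsilyl chloride, CC(C)(C)[Si](C)(C)Cl
Why: Standard silylation of a secondary alcohol; the ether keeps O7 out of acetal formation in step 9 and is cleaved by the same acid as the acetal at the end.

Step 5
Reactants: 7 (3S)-3-[(tert-butyldimethylsilyl)oxy]hex-5-en-1-yl 2,2-dimethylpropanoate
Product: 9 (3R)-3-[(tert-butyldimethylsilyl)oxy]-5-oxopentyl 2,2-dimethylpropanoate, via ozonide 8 (not isolated)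
Conditions: O3, CH2Cl2, −78 °C; then PPh3, −78 °C → rt
Reagents that add atoms: ozone, [O-][O+]=O
Why: Ozonolysis of the only alkene with reductive cleavage of ozonide 8; the C7 centre is untouched (its descriptor changes only because the priorities change), and the β-silyloxy aldehyde is carried on crude to avoid elimination.

Step 6
Reactants: 9 (3R)-3-[(tert-butyldimethylsilyl)oxy]-5-oxopentyl 2,2-dimethylpropanoate; 10 (+)-B-allyldiisopinocampheylborane (from (−)-α-pinene)
Product: 12 (3R,5R)-3-[(tert-butyldimethylsilyl)oxy]-5-hydroxyoct-7-en-1-yl 2,2-dimethylpropanoate, via borinate ester 11 (not isolated)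
Conditions: 10 (1.3 equiv), Et2O, −78 °C; then 3 M NaOH, 30% H2O2, 0 °C → rt
Reagents that add atoms: none
Why: Brown allylboration with the enantiomeric borane, which adds to the Re face of 9 and should set C9 as (R), anti to C7; β-silyloxy aldehydes have little intrinsic 1,3-bias, so the reagent decides.

Step 7
Reactants: 13 octanal; 14 vinylmagnesium bromide
Product: 15 (±)-dec-1-en-3-ol
Conditions: THF, −78 → 0 °C; aq. NH4Cl
Reagents that add atoms: none
Why: Grignard 1,2-addition to an aldehyde; the carbinol (future C13) is made racemic on purpose because the key step erases it.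

Step 8
Reactants: 12 (3R,5R)-3-[(tert-butyldimethylsilyl)oxy]-5-hydroxyoct-7-en-1-yl 2,2-dimethylpropanoate; 15 (±)-dec-1-en-3-ol
Product: 16 (3R,5R,7E)-3-[(tert-butyldimethylsilyl)oxy]-5,9-dihydroxyhexadec-7-en-1-yl 2,2-dimethylpropanoate (both C13 epimers)
Conditions: 15 (3 equiv), second-generation Hoveyda–Grubbs catalyst (H2IMes)Cl2Ru=CH(C6H4-2-OiPr) (5 mol %), CH2Cl2, 40 °C
Reagents that add atoms: none
Why: Olefin cross-metathesis between a type-1 terminal alkene and an excess of a slowly dimerising secondary allylic alcohol; the E alkene is the thermodynamic outcome and free hydroxyls are tolerated by the ruthenium carbene.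

Step 9
Reactants: 16 (3R,5R,7E)-3-[(tert-butyldimethylsilyl)oxy]-5,9-dihydroxyhexadec-7-en-1-yl 2,2-dimethylpropanoate; 17 benzaldehyde dimethyl acetal
Product: 19 (3R)-3-[(tert-butyldimethylsilyl)oxy]-4-[(2S,4R,6S)-6-[(1E)-non-1-en-1-yl]-2-phenyl-1,3-dioxan-4-yl]butyl 2,2-dimethylpropanoate, via transposed diol 18 (not isolated)
Conditions: Re2O7 (5 mol %), 17 (3 equiv), CH2Cl2, 0 °C → rt
Reagents that add atoms: none
Why: Re2O7 condenses with the C13 hydroxyl to a perrhenate ester that rearranges through a chair-like [3,3] transition state, moving oxygen to C11 and the alkene to C12=C13 with the heptyl group pseudo-equatorial (E). The shift is reversible and, through the ion-pair character of the allylic termini, visits both C11 configurations; this is the known rhenium-oxide-catalysed 1,3-transposition of allylic alcohols with capture as a 1,3-diol acetal. Only transposed diol 18 can exchange both methoxy groups of 17: the first C–O bond forms intermolecularly and the second closes the 1,3-dioxane by 6-endo-trig attack of the remaining hydroxyl on the O-alkyl benzylic oxocarbenium ion. C11 is set under thermodynamic control by C9, because the other C11 epimer would carry an axial substituent in the chair dioxane and the still-allylic C11–O bond can re-ionise until the cis isomer is reached. The acetal carbon equilibrates likewise to phenyl equatorial, so the 2,4,6-cis,cis compound 19 should be the common end point of both C13 epimers of 16. The step needs oxygen at C11 and not C13, syn to C9, and an E alkene. These are secured by the C9 hydroxyl being 1,3 only to C11, by the fixed C9 centre, and by the E geometry of 16, which keeps O9 from reaching C13 to form a dihydropyran; the C7 silyl ether and the pivalate cannot enter an acetal.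

Step 10
Reactants: 19 (3R)-3-[(tert-butyldimethylsilyl)oxy]-4-[(2S,4R,6S)-6-[(1E)-non-1-en-1-yl]-2-phenyl-1,3-dioxan-4-yl]butyl 2,2-dimethylpropanoate
Product: 20 (3R)-3-[(tert-butyldimethylsilyl)oxy]-4-[(2R,4R,6R)-6-nonyl-2-phenyl-1,3-dioxan-4-yl]butyl 2,2-dimethylpropanoate
Conditions: H2 (1–3 atm), (Ph3P)3RhCl (10 mol %), benzene/EtOH 1:1, rt
Reagents that add atoms: none
Why: Homogeneous rhodium-catalysed hydrogenation should reduce the disubstituted alkene without hydrogenolysis of the benzylidene acetal or the allylic C11–O bond, which heterogeneous palladium would put at risk; the descriptors at C11 and the acetal carbon change by priority only.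

Step 11
Reactants: 20 (3R)-3-[(tert-butyldimethylsilyl)oxy]-4-[(2R,4R,6R)-6-nonyl-2-phenyl-1,3-dioxan-4-yl]butyl 2,2-dimethylpropanoate
Product: 21 (3R)-3-[(tert-butyldimethylsilyl)oxy]-4-[(2R,4R,6R)-6-nonyl-2-phenyl-1,3-dioxan-4-yl]butan-1-ol
Conditions: iBu2AlH (2.5 equiv), CH2Cl2, −78 °C; aq. potassium sodium tartrate
Reagents that add atoms: none
Why: Reductive ester cleavage with an aluminium hydride; at −78 °C the benzylidene acetal should not be opened and the silyl ether is inert.

Step 12
Reactants: 21 (3R)-3-[(tert-butyldimethylsilyl)oxy]-4-[(2R,4R,6R)-6-nonyl-2-phenyl-1,3-dioxan-4-yl]butan-1-ol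
Product: 22 (3S)-3-[(tert-butyldimethylsilyl)oxy]-4-[(2R,4R,6R)-6-nonyl-2-phenyl-1,3-dioxan-4-yl]butanal
Conditions: TEMPO (10 mol %), PhI(OAc)2 (1.1 equiv), CH2Cl2, rt
Reagents that add atoms: none
Why: Oxoammonium oxidation of the primary alcohol under non-basic conditions, so the β-silyloxy aldehyde should not eliminate; no stereocentre is affected (C7 changes descriptor by priority only).

Step 13
Reactants: 22 (3S)-3-[(tert-butyldimethylsilyl)oxy]-4-[(2R,4R,6R)-6-nonyl-2-phenyl-1,3-dioxan-4-yl]butanal; 4 (−)-B-allyldiisopinocampheylborane (from (+)-α-pinene)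
Product: 24 (4S,6R)-6-[(tert-butyldimethylsilyl)oxy]-7-[(2R,4R,6R)-6-nonyl-2-phenyl-1,3-dioxan-4-yl]hept-1-en-4-ol, via borinate ester 23 (not isolated)
Conditions: 4 (1.5 equiv), Et2O, −78 °C; then 3 M NaOH, 30% H2O2, 0 °C → rt
Reagents that add atoms: none
Why: Brown allylboration; borane 4 adds to the Si face of 22 and should set C5 as (S), anti to C7, under reagent control, with acetal and silyl ether inert to the borane and to the oxidative work-up.

Step 14
Reactants: 24 (4S,6R)-6-[(tert-butyldimethylsilyl)oxy]-7-[(2R,4R,6R)-6-nonyl-2-phenyl-1,3-dioxan-4-yl]hept-1-en-4-ol; 25 acryloyl chloride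
Product: 26 (4S,6S)-6-[(tert-butyldimethylsilyl)oxy]-7-[(2R,4R,6R)-6-nonyl-2-phenyl-1,3-dioxan-4-yl]hept-1-en-4-yl prop-2-enoate
Conditions: 25 (1.5 equiv), Et3N, DMAP (cat.), CH2Cl2, 0 °C
Reagents that add atoms: none
Why: O-Acylation of the secondary alcohol with an acid chloride under amine base brings in C1–C2 of the lactone; the C5 configuration is retained because only the O–H bond reacts.

Step 15
Reactants: 26 (4S,6S)-6-[(tert-butyldimethylsilyl)oxy]-7-[(2R,4R,6R)-6-nonyl-2-phenyl-1,3-dioxan-4-yl]hept-1-en-4-yl prop-2-enoate
Product: 27 (6S)-6-[(2S)-2-[(tert-butyldimethylsilyl)oxy]-3-[(2R,4R,6R)-6-nonyl-2-phenyl-1,3-dioxan-4-yl]propyl]-5,6-dihydro-2H-pyran-2-one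
Conditions: second-generation Grubbs catalyst (H2IMes)(PCy3)Cl2Ru=CHPh (5 mol %), CH2Cl2 (5 mM), 40 °C
Reagents that add atoms: none
Why: Ring-closing metathesis of the acrylate and the terminal alkene forms C2=C3 and the six-membered unsaturated lactone with the ring enforcing the cis alkene; these are the only two alkenes in the molecule.

Step 16
Reactants: 27 (6S)-6-[(2S)-2-[(tert-butyldimethylsilyl)oxy]-3-[(2R,4R,6R)-6-nonyl-2-phenyl-1,3-dioxan-4-yl]propyl]-5,6-dihydro-2H-pyran-2-one
Product: 28 (6S)-6-[(2S,4R,6R)-2,4,6-trihydroxypentadecyl]-5,6-dihydro-2H-pyran-2-one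
Conditions: 3 M aq. HCl, THF, rt
Reagents that add atoms: none
Why: Acid hydrolysis cleaves the benzylidene acetal and the silyl ether in one operation; acid is used because base would promote oxa-Michael addition of the C7 hydroxyl to the enoate, and no stereocentre is touched.

## Compound list

1 | propane-1,3-diol | OCCCO | starting material
2 | 3-hydroxypropyl 2,2-dimethylpropanoate | CC(C)(C)C(=O)OCCCO | intermediate
3 | 3-oxopropyl 2,2-dimethylpropanoate | CC(C)(C)C(=O)OCCC=O | intermediate
4 | (−)-B-allyldiisopinocampheylborane, allylbis[(1R,2S,3R,5R)-2,6,6-trimethylbicyclo[3.1.1]heptan-3-yl]borane, from (+)-α-pinene | C=CCB([C@@H]1C[C@@H]2C[C@H]([C@H]1C)C2(C)C)[C@@H]1C[C@@H]2C[C@H]([C@H]1C)C2(C)C | starting material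
5 | O-diisopinocampheylboryl (borinate) ester of 6 | C=CC[C@H](OB([C@@H]1C[C@@H]2C[C@H]([C@H]1C)C2(C)C)[C@@H]1C[C@@H]2C[C@H]([C@H]1C)C2(C)C)CCOC(=O)C(C)(C)C | intermediate (not isolated)
6 | (3S)-3-hydroxyhex-5-en-1-yl 2,2-dimethylpropanoate | C=CC[C@H](O)CCOC(=O)C(C)(C)C | intermediate
7 | (3S)-3-[(tert-butyldimethylsilyl)oxy]hex-5-en-1-yl 2,2-dimethylpropanoate | C=CC[C@H](O[Si](C)(C)C(C)(C)C)CCOC(=O)C(C)(C)C | intermediate
8 | (3R)-3-[(tert-butyldimethylsilyl)oxy]-4-(1,2,4-trioxolan-3-yl)butyl 2,2-dimethylpropanoate (ozonide, trioxolane carbon unassigned) | O1COOC1C[C@H](O[Si](C)(C)C(C)(C)C)CCOC(=O)C(C)(C)C | intermediate (not isolated)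
9 | (3R)-3-[(tert-butyldimethylsilyl)oxy]-5-oxopentyl 2,2-dimethylpropanoate | O=CC[C@H](O[Si](C)(C)C(C)(C)C)CCOC(=O)C(C)(C)C | intermediate
10 | (+)-B-allyldiisopinocampheylborane, allylbis[(1S,2R,3S,5S)-2,6,6-trimethylbicyclo[3.1.1]heptan-3-yl]borane, from (−)-α-pinene | C=CCB([C@H]1C[C@H]2C[C@@H]([C@@H]1C)C2(C)C)[C@H]1C[C@H]2C[C@@H]([C@@H]1C)C2(C)C | starting material
11 | O-diisopinocampheylboryl (borinate) ester of 12 | C=CC[C@@H](OB([C@H]1C[C@H]2C[C@@H]([C@@H]1C)C2(C)C)[C@H]1C[C@H]2C[C@@H]([C@@H]1C)C2(C)C)C[C@H](O[Si](C)(C)C(C)(C)C)CCOC(=O)C(C)(C)C | intermediate (not isolated)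
12 | (3R,5R)-3-[(tert-butyldimethylsilyl)oxy]-5-hydroxyoct-7-en-1-yl 2,2-dimethylpropanoate | C=CC[C@@H](O)C[C@H](O[Si](C)(C)C(C)(C)C)CCOC(=O)C(C)(C)C | intermediate
13 | octanal | CCCCCCCC=O | starting material
14 | vinylmagnesium bromide | C=C[Mg]Br | starting material
15 | (±)-dec-1-en-3-ol | C=CC(O)CCCCCCC | intermediate
16 | (3R,5R,7E)-3-[(tert-butyldimethylsilyl)oxy]-5,9-dihydroxyhexadec-7-en-1-yl 2,2-dimethylpropanoate, both epimers at chain C9 (C13 of the target numbering) | CCCCCCCC(O)/C=C/C[C@@H](O)C[C@H](O[Si](C)(C)C(C)(C)C)CCOC(=O)C(C)(C)C | intermediate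
17 | benzaldehyde dimethyl acetal, (dimethoxymethyl)benzene | COC(OC)c1ccccc1 | starting material
18 | (3R,5R,7S,8E)-3-[(tert-butyldimethylsilyl)oxy]-5,7-dihydroxyhexadec-8-en-1-yl 2,2-dimethylpropanoate | CCCCCCC/C=C/[C@@H](O)C[C@@H](O)C[C@H](O[Si](C)(C)C(C)(C)C)CCOC(=O)C(C)(C)C | intermediate (not isolated)
19 | (3R)-3-[(tert-butyldimethylsilyl)oxy]-4-[(2S,4R,6S)-6-[(1E)-non-1-en-1-yl]-2-phenyl-1,3-dioxan-4-yl]butyl 2,2-dimethylpropanoate (2,4,6-cis,cis) | CCCCCCC/C=C/[C@@H]1C[C@@H](O[C@H](c2ccccc2)O1)C[C@H](O[Si](C)(C)C(C)(C)C)CCOC(=O)C(C)(C)C | intermediate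
20 | (3R)-3-[(tert-butyldimethylsilyl)oxy]-4-[(2R,4R,6R)-6-nonyl-2-phenyl-1,3-dioxan-4-yl]butyl 2,2-dimethylpropanoate | CCCCCCCCC[C@@H]1C[C@@H](O[C@H](c2ccccc2)O1)C[C@H](O[Si](C)(C)C(C)(C)C)CCOC(=O)C(C)(C)C | intermediate
21 | (3R)-3-[(tert-butyldimethylsilyl)oxy]-4-[(2R,4R,6R)-6-nonyl-2-phenyl-1,3-dioxan-4-yl]butan-1-ol | CCCCCCCCC[C@@H]1C[C@@H](O[C@H](c2ccccc2)O1)C[C@H](O[Si](C)(C)C(C)(C)C)CCO | intermediate
22 | (3S)-3-[(tert-butyldimethylsilyl)oxy]-4-[(2R,4R,6R)-6-nonyl-2-phenyl-1,3-dioxan-4-yl]butanal | CCCCCCCCC[C@@H]1C[C@@H](O[C@H](c2ccccc2)O1)C[C@H](O[Si](C)(C)C(C)(C)C)CC=O | intermediate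
23 | O-diisopinocampheylboryl (borinate) ester of 24 | CCCCCCCCC[C@@H]1C[C@@H](O[C@H](c2ccccc2)O1)C[C@H](O[Si](C)(C)C(C)(C)C)C[C@@H](OB([C@@H]3C[C@@H]4C[C@H]([C@H]3C)C4(C)C)[C@@H]3C[C@@H]4C[C@H]([C@H]3C)C4(C)C)CC=C | intermediate (not isolated)
24 | (4S,6R)-6-[(tert-butyldimethylsilyl)oxy]-7-[(2R,4R,6R)-6-nonyl-2-phenyl-1,3-dioxan-4-yl]hept-1-en-4-ol | CCCCCCCCC[C@@H]1C[C@@H](O[C@H](c2ccccc2)O1)C[C@H](O[Si](C)(C)C(C)(C)C)C[C@@H](O)CC=C | intermediate
25 | acryloyl chloride (prop-2-enoyl chloride) | C=CC(=O)Cl | starting material
26 | (4S,6S)-6-[(tert-butyldimethylsilyl)oxy]-7-[(2R,4R,6R)-6-nonyl-2-phenyl-1,3-dioxan-4-yl]hept-1-en-4-yl prop-2-enoate | CCCCCCCCC[C@@H]1C[C@@H](O[C@H](c2ccccc2)O1)C[C@H](O[Si](C)(C)C(C)(C)C)C[C@@H](OC(=O)C=C)CC=C | intermediate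
27 | (6S)-6-[(2S)-2-[(tert-butyldimethylsilyl)oxy]-3-[(2R,4R,6R)-6-nonyl-2-phenyl-1,3-dioxan-4-yl]propyl]-5,6-dihydro-2H-pyran-2-one | CCCCCCCCC[C@@H]1C[C@@H](O[C@H](c2ccccc2)O1)C[C@H](O[Si](C)(C)C(C)(C)C)C[C@@H]1CC=CC(=O)O1 | intermediate
28 | (6S)-6-[(2S,4R,6R)-2,4,6-trihydroxypentadecyl]-5,6-dihydro-2H-pyran-2-one | CCCCCCCCC[C@@H](O)C[C@@H](O)C[C@H](O)C[C@@H]1CC=CC(=O)O1 | target

## Step count and least certain steps

Total: 16 steps. Longest linear sequence: 15 steps (steps 1–6 and 8–16, from 1 to 28); step 7 is a one-step side branch.

**Step 9 (key step).**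
- What may go wrong: acid released from Re2O7 may strip the C7 silyl ether, after which acetals scramble between the 7,9- and 9,11-diols. The allylic system may ionise too freely and lose a proton to give a diene. It may also isomerise the alkene so that O9 closes onto C13. Equilibration may stop early and leave the C11-epimeric acetal.
- Fallback: it sets out from 12 and returns at 20, using substrate-controlled iodocyclisation instead of transposition. Alcohol 12 is acylated with Boc2O and DMAP to the tert-butyl carbonate F1. IBr in toluene at −80 °C closes the cis cyclic iodocarbonate F2, with C9 directing C11. K2CO3 in MeOH gives the syn epoxy alcohol F3. Octylmagnesium bromide with catalytic CuI opens the epoxide at C12 to the syn diol F4. Acetal exchange of F4 with 17 under camphorsulfonic acid in CH2Cl2 gives 20, so step 10 is skipped.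

**Step 8 (cross-metathesis).**
- What may go wrong: homodimerisation may compete, ruthenium hydrides may isomerise the allylic alcohol to a saturated ketone, and E/Z control may be incomplete.
- Fallback: it sets out from 12 and returns at 16, forming the C13–C14 bond after the metathesis instead of before. Cross-metathesis of 12 with crotonaldehyde under the same ruthenium catalyst gives the (E)-enal F5. 1,2-Addition of heptylmagnesium bromide (2.2 equiv, THF, −78 °C) then gives 16 as the same epimer mixture.

**Step 10 (hydrogenation).**
- What may go wrong: reduction of the 1,2-disubstituted alkene next to the acetal may be slow, or rhodium may migrate the double bond toward C11 and form an enol ether, which would destroy the C11 centre.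
- Fallback: it sets out from 19 and returns at 20 without a new compound. The reduction is moved from metal catalysis to stoichiometric diimide, generated from 2-nitrobenzenesulfonyl hydrazide and Et3N in CH2Cl2. This concerted hydrogen transfer involves no metal hydride and cannot isomerise the alkene or cleave C–O bonds.

**Step 16 (deprotection).**
- What may go wrong: the freed C7 hydroxyl may add to C3 of the enoate, forming a six-membered ether ring, during the time the robust benzylidene acetal needs for hydrolysis; forcing acid may also open or isomerise the lactone.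
- Fallback: it sets out from 26 and returns at 28 by reversing the order of ring closure and deprotection. Acrylate 26 is hydrolysed with the same aqueous acid to the triol acrylate F6; conjugate addition there would need an eight-membered ring. Ring-closing metathesis of F6 with the second-generation Grubbs catalyst (H2IMes)(PCy3)Cl2Ru=CHPh then forms the lactone under neutral conditions, so the unsaturated lactone never meets acid.

## Further compounds

F1 | step 9 | (3R,5R)-5-[(tert-butoxycarbonyl)oxy]-3-[(tert-butyldimethylsilyl)oxy]oct-7-en-1-yl 2,2-dimethylpropanoate | C=CC[C@@H](OC(=O)OC(C)(C)C)C[C@H](O[Si](C)(C)C(C)(C)C)CCOC(=O)C(C)(C)C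
F2 | step 9 | (3R)-3-[(tert-butyldimethylsilyl)oxy]-4-[(4R,6S)-6-(iodomethyl)-2-oxo-1,3-dioxan-4-yl]butyl 2,2-dimethylpropanoate (cis) | IC[C@@H]1C[C@@H](OC(=O)O1)C[C@H](O[Si](C)(C)C(C)(C)C)CCOC(=O)C(C)(C)C
F3 | step 9 | (3R,5R)-3-[(tert-butyldimethylsilyl)oxy]-5-hydroxy-6-[(2S)-oxiran-2-yl]hexyl 2,2-dimethylpropanoate | C1O[C@H]1C[C@@H](O)C[C@H](O[Si](C)(C)C(C)(C)C)CCOC(=O)C(C)(C)C
F4 | step 9 | (3R,5R,7R)-3-[(tert-butyldimethylsilyl)oxy]-5,7-dihydroxyhexadecyl 2,2-dimethylpropanoate | CCCCCCCCC[C@@H](O)C[C@@H](O)C[C@H](O[Si](C)(C)C(C)(C)C)CCOC(=O)C(C)(C)C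
F5 | step 8 | (3R,5R,7E)-3-[(tert-butyldimethylsilyl)oxy]-5-hydroxy-9-oxonon-7-en-1-yl 2,2-dimethylpropanoate | O=C/C=C/C[C@@H](O)C[C@H](O[Si](C)(C)C(C)(C)C)CCOC(=O)C(C)(C)C
F0 | step 10 | none | none
F6 | step 16 | (4S,6S,8R,10R)-6,8,10-trihydroxynonadec-1-en-4-yl prop-2-enoate | CCCCCCCCC[C@@H](O)C[C@@H](O)C[C@H](O)C[C@@H](OC(=O)C=C)CC=C
A1 | alternative 1 | (4R,6R)-nona-1,8-diene-4,6-diol | C=CC[C@@H](O)C[C@H](O)CC=C
A2 | alternative 2 | 2-[(2R)-2-[(tert-butyldimethylsilyl)oxy]-3-[(4R,6R)-2,2-dimethyl-6-nonyl-1,3-dioxan-4-yl]propyl]cyclopentan-1-one (both epimers at the ring carbon) | CCCCCCCCC[C@@H]1C[C@@H](OC(C)(C)O1)C[C@H](O[Si](C)(C)C(C)(C)C)CC2CCCC2=O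
A3 | alternative 2 | (6S)-6-[(2S)-2-[(tert-butyldimethylsilyl)oxy]-3-[(4R,6R)-2,2-dimethyl-6-nonyl-1,3-dioxan-4-yl]propyl]oxan-2-one | CCCCCCCCC[C@@H]1C[C@@H](OC(C)(C)O1)C[C@H](O[Si](C)(C)C(C)(C)C)C[C@@H]2CCCC(=O)O2
A4 | alternative 3 | (3S)-3-[(tert-butyldimethylsilyl)oxy]-4-[(4R,6R)-2,2-dimethyl-6-nonyl-1,3-dioxan-4-yl]butanal | CCCCCCCCC[C@@H]1C[C@@H](OC(C)(C)O1)C[C@H](O[Si](C)(C)C(C)(C)C)CC=O
A5 | alternative 3 | (E)-1-methoxybuta-1,3-diene | CO/C=C/C=C
A6 | alternative 3 | (2R,6S)-6-[(2R)-2-[(tert-butyldimethylsilyl)oxy]-3-[(4R,6R)-2,2-dimethyl-6-nonyl-1,3-dioxan-4-yl]propyl]-2-methoxy-5,6-dihydro-2H-pyran (cis) | CCCCCCCCC[C@@H]1C[C@@H](OC(C)(C)O1)C[C@H](O[Si](C)(C)C(C)(C)C)C[C@@H]2CC=C[C@H](OC)O2
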